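**Plan**
1. Retrosynthesis: the eight benzyl ethers, the methyl ester and one acetate go last; the upper C3–OH is traced back to C3–B; then O1–C2 and C3–C4 of the upper pyran ring C are cut together (retro-[4+2]) into an ortho-quinone methide and a (Z)-β-borylstyrene; the quinone methide precursor is cut at C4–C4a (phenol plus aldehyde), and the lower unit at C8–CHO and C4–CH2CO2Me back to (−)-epicatechin.
2. Enabling feature: in the upper unit the phenolic O1 of phloroglucinol ring A is ortho to the doubly benzylic C4, so O1=C8a–C4a=C4 can be unveiled as a 1-oxadiene, and C2 carries an electron-rich aryl group, so C2=C3 can come from a styrene.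
3. Forward order: lower flavan first (epicatechin → C4 acetic ester → C8 aldehyde), ring A joined as a phenol to give an ortho-hydroxybenzhydrol, then ring C closed and ring B brought in by the cycloaddition, then C–B oxidation with saponification, then hydrogenolysis.
4. Stereochemistry: lower C2/C3 from (−)-epicatechin, lower C4 by attack anti to the participating 3-acetate; upper C2/C3 cis from the (Z)-alkene, C3/C4 trans from the endo transition state, absolute sense from a chiral phosphoric acid; C–B to C–OH with retention.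

Key step: step 9

Assumption: the sense of induction of the chiral phosphoric acid in step 9 cannot be derived with confidence for this diene; the (R)-acid is written, and the (S)-acid takes its place if a trial shows the other sense.

Locants are flavan locants; in the dimers "upper" and "lower" name the two flavan units.

Step 1
Reactants: 1 3,4-bis(benzyloxy)benzaldehyde
Product: 2 1,2-bis(benzyloxy)-4-ethynylbenzene
Conditions: dimethyl (1-diazo-2-oxopropyl)phosphonate, K2CO3, MeOH, 0 °C → rt
Reagents that add atoms: dimethyl (1-diazo-2-oxopropyl)phosphonate, CC(=O)C(=[N+]=[N-])P(=O)(OC)OC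
Why: Seyferth–Gilbert homologation in the Ohira–Bestmann form: methanolysis of the reagent gives dimethyl (diazomethyl)phosphonate, whose anion adds to the aldehyde, and the alkylidene carbene rearranges to the terminal alkyne under conditions that benzyl ethers tolerate.

Step 2
Reactants: 2 1,2-bis(benzyloxy)-4-ethynylbenzene
Product: 3 (Z)-2-{2-[3,4-bis(benzyloxy)phenyl]ethenyl}-4,4,5,5-tetramethyl-1,3,2-dioxaborolane
Conditions: pinacolborane, [Rh(cod)Cl]2 (1.5 mol %), P(iPr)3 (6 mol %), Et3N, cyclohexane, rt
Reagents that add atoms: pinacolborane, CC1(C)OBOC1(C)C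
Why: rhodium-catalysed trans-hydroboration of a terminal alkyne (through a rhodium vinylidene) should place boron on the terminal carbon and give the (Z)-alkenylboronate, the geometry that later becomes the 2,3-cis relation.

Step 3
Reactants: 4 (−)-epicatechin
Product: 5 5,7,3',4'-tetra-O-benzyl-(−)-epicatechin, (2R,3R)-5,7-bis(benzyloxy)-2-[3,4-bis(benzyloxy)phenyl]chroman-3-ol
Conditions: BnBr (4.4 equiv), K2CO3, DMF, 0 °C → rt, argon
Reagents that add atoms: benzyl bromide, BrCc1ccccc1
Why: Williamson ether synthesis; carbonate deprotonates only the four phenols, so the secondary 3-hydroxyl stays free and C2 is not epimerised.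

Step 4
Reactants: 5 5,7,3',4'-tetra-O-benzyl-(−)-epicatechin
Product: 6 (2R,3R,4S)-5,7-bis(benzyloxy)-2-[3,4-bis(benzyloxy)phenyl]-4-(2-ethoxyethoxy)chroman-3-ol (4β ether; 2,3-cis, 3,4-trans)
Conditions: DDQ (2 equiv), 2-ethoxyethanol (excess), CH2Cl2, rt
Reagents that add atoms: 2-ethoxyethanol, CCOCCO
Why: DDQ benzylic oxidation removes hydride from C4, activated by the 5- and 7-benzyloxy groups, and the alcohol should add to the cation from the face opposite the 3-hydroxyl and 2-aryl groups, as is known for benzylated flavan-3-ols.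

Step 5
Reactants: 6 the 4β-(2-ethoxyethoxy) alcohol
Product: 7 (2R,3R,4S)-5,7-bis(benzyloxy)-2-[3,4-bis(benzyloxy)phenyl]-4-(2-ethoxyethoxy)chroman-3-yl acetate
Conditions: Ac2O, DMAP (cat.), pyridine, rt
Reagents that add atoms: acetic anhydride, CC(=O)OC(C)=O
Why: DMAP-catalysed acylation of the secondary alcohol; the acetate serves as participating group in step 6 and as protection in steps 7 to 9.

Step 6
Reactants: 7 the 3-O-acetyl 4β-(2-ethoxyethoxy) ether
Product: 9 methyl 2-{(2R,3R,4S)-3-acetoxy-5,7-bis(benzyloxy)-2-[3,4-bis(benzyloxy)phenyl]chroman-4-yl}acetate (3,4-trans), via acetoxonium-bridged C4 cation triflate 8 (not isolated)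
Conditions: 1-(tert-butyldimethylsilyloxy)-1-methoxyethene (3 equiv), TMSOTf (0.2 equiv), CH2Cl2, −78 °C
Reagents that add atoms: 1-(tert-butyldimethylsilyloxy)-1-methoxyethene, COC(=C)O[Si](C)(C)C(C)(C)C
Why: Mukaiyama-type SN1 substitution in which TMSOTf ionises the C4 ether, the 3-acetate bridges the cation on its own face (8), and the ketene silyl acetal should therefore attack C4 from the opposite face and set the 3,4-trans (4β) centre, its excess and high nucleophilicity outrunning self-condensation at C8.

Step 7
Reactants: 9 the 4β-(methoxycarbonylmethyl) flavan acetate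
Product: 11 methyl 2-{(2R,3R,4S)-3-acetoxy-5,7-bis(benzyloxy)-2-[3,4-bis(benzyloxy)phenyl]-8-formylchroman-4-yl}acetate, via C8 dimethyliminium chloride 10 (not isolated)
Conditions: POCl3, DMF, 0 °C → 50 °C; then aq NaOAc
Reagents that add atoms: N,N-dimethylformamide, CN(C)C=O; water, O
Why: Vilsmeier–Haack formylation of the phloroglucinol-type ring, expected at C8 (flanked by one benzyloxy group and the ring oxygen) and not at C6 (between two benzyloxy groups), in line with the known C8 preference of electrophiles for 5,7-di-O-benzylflavans; the catechol diether ring is too weakly activated to react.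

Step 8
Reactants: 11 the 8-formyl flavan; 12 3,5-bis(benzyloxy)phenol
Product: 14 methyl 2-{(2R,3R,4S)-3-acetoxy-5,7-bis(benzyloxy)-2-[3,4-bis(benzyloxy)phenyl]-8-[(2,4-bis(benzyloxy)-6-hydroxyphenyl)(hydroxy)methyl]chroman-4-yl}acetate (both carbinol epimers), via bromomagnesium 3,5-bis(benzyloxy)phenoxide 13 (not isolated)
Conditions: 12, EtMgBr (0.98 equiv to 12), Et2O, 0 °C; solvent changed to CH2Cl2; 11, rt; sat. aq NH4Cl, 0 °C
Reagents that add atoms: none
Why: magnesium-phenoxide-mediated ortho-specific hydroxyalkylation, in which the aldehyde binds to magnesium and is delivered to the ortho carbon through a six-membered chelate (the two ortho positions of 12 are equivalent) under non-acidic conditions that spare the ester, the acetate and the ionisable benzhydrol; the carbinol centre forms as both epimers and is erased in step 9.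

Step 9
Reactants: 14 the ortho-hydroxybenzhydrol; 3 the (Z)-alkenylboronate
Product: 16 the upper-ring-C cycloadduct, a benzylated epicatechin-(4β→8)-epicatechin in which a pinacolboryl group stands in the place and configuration of the upper 3-hydroxyl (upper unit 2,3-cis and 3,4-trans; lower unit unchanged), via ortho-quinone methide 15 (not isolated)
Conditions: 3 (4 equiv), (R)-3,3'-bis(2,4,6-triisopropylphenyl)-1,1'-binaphthyl-2,2'-diyl hydrogen phosphate (10 mol %), 5 Å molecular sieves, toluene, 0 °C → rt, 14 added over 6 h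
Reagents that add atoms: none
Why: Proposed new method: the phosphoric acid ionises the doubly activated benzhydrol to ortho-quinone methide 15, a 1-oxadiene (O1=C8a–C4a=C4 of the future upper unit) held on the phosphate by a hydrogen bond, which adds the electron-rich (Z)-alkene of 3 in an inverse-electron-demand hetero-Diels–Alder reaction where the C3–C4 bond runs ahead and the charge building at C2 is carried by the para-benzyloxyphenyl group and the adjacent C–B bond until O1 closes on it. The closest known reaction types are the Brønsted-acid-catalysed [4+2] addition of ortho-quinone methides from ortho-hydroxybenzhydrols to styrenes, which gives 2-arylchromans, and the Diels–Alder reaction of alkenylboronates with the C–B bond kept; a β-borylstyrene as the 2π partner of an ortho-quinone methide is the new element. Ring C of the upper unit is closed by this suprafacial [4+2] addition (in the stepwise limit a Michael addition followed by 6-exo-trig capture of the benzylic cation by the phenol oxygen). The 2,3-cis relation should follow from the (Z) geometry of 3; the 3,4-trans relation from the endo transition state, in which boron and the aryl group of 3 lie under the oxadiene and boron is antiperiplanar across the forming C3–C4 bond to the methide aryl group, which sits syn to the carbonyl oxygen because the peri 5-benzyloxy group disfavours the other position; and the absolute sense from the chiral phosphate covering one face of 15. The step needs regioselectivity (aryl at C2, boron at C3), secured because boron has no lone pair and leaves the aryl group as the only donor polarising the alkene, and chemoselectivity against Friedel–Crafts self-condensation of 15 at the free positions of its phloroglucinol rings, for which the excess of 3 and the slow addition of 14 are provided.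

Step 10
Reactants: 16 the boryl cycloadduct
Product: 17 octa-O-benzyl epicatechin-(4β→8)-4β-(carboxymethyl)epicatechin (upper unit 2R,3R,4R; lower unit 2R,3R,4S; both 3-hydroxyls and the acid free)
Conditions: 30 % aq H2O2, LiOH·H2O, THF/MeOH/H2O, 0 °C → rt; aq Na2SO3; 1 M HCl to pH 4
Reagents that add atoms: hydrogen peroxide, OO; lithium hydroxide, [Li+].[OH-]
Why: boronate oxidation (hydroperoxide adds to boron and C3 migrates to oxygen with retention, so the hydroxyl appears cis to the C2 aryl group and trans to C4) should run alongside saponification of the methyl ester and the lower 3-acetate, and with all phenols benzylated the base can neither oxidise the rings nor epimerise C2.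

Step 11
Reactants: 17 the octa-O-benzyl dihydroxy acid
Product: 18 the target, epicatechin-(4β→8)-4β-(carboxymethyl)epicatechin
Conditions: H2 (1 atm), 20 % Pd(OH)2/C, THF/MeOH/H2O (20:20:1), rt; filtration, lyophilisation
Reagents that add atoms: none
Why: hydrogenolysis of the eight benzyl ethers under neutral conditions, the usual end of benzylated procyanidin syntheses, should leave the flavan C2–O bonds, the interflavan C4–C8 bond and all stereocentres untouched and avoid acid-induced lactonisation onto the 5-hydroxyl.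

**Compound list**
1 | 3,4-bis(benzyloxy)benzaldehyde | O=Cc1ccc(OCc2ccccc2)c(OCc2ccccc2)c1 | starting material
2 | 1,2-bis(benzyloxy)-4-ethynylbenzene | C#Cc1ccc(OCc2ccccc2)c(OCc2ccccc2)c1 | intermediate
3 | (Z)-2-{2-[3,4-bis(benzyloxy)phenyl]ethenyl}-4,4,5,5-tetramethyl-1,3,2-dioxaborolane | CC1(C)OB(/C=C\c2ccc(OCc3ccccc3)c(OCc3ccccc3)c2)OC1(C)C | intermediate
4 | (−)-epicatechin, (2R,3R)-2-(3,4-dihydroxyphenyl)chromane-3,5,7-triol | C1c2c(O)cc(O)cc2O[C@H](c2ccc(O)c(O)c2)[C@@H]1O | starting material
5 | 5,7,3',4'-tetra-O-benzyl-(−)-epicatechin (2R,3R) | C1c2c(OCc3ccccc3)cc(OCc3ccccc3)cc2O[C@H](c2ccc(OCc3ccccc3)c(OCc3ccccc3)c2)[C@@H]1O | intermediate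
6 | (2R,3R,4S)-5,7-bis(benzyloxy)-2-[3,4-bis(benzyloxy)phenyl]-4-(2-ethoxyethoxy)chroman-3-ol (4β ether) | CCOCCO[C@H]1c2c(OCc3ccccc3)cc(OCc3ccccc3)cc2O[C@H](c2ccc(OCc3ccccc3)c(OCc3ccccc3)c2)[C@@H]1O | intermediate
7 | (2R,3R,4S)-5,7-bis(benzyloxy)-2-[3,4-bis(benzyloxy)phenyl]-4-(2-ethoxyethoxy)chroman-3-yl acetate | CCOCCO[C@H]1c2c(OCc3ccccc3)cc(OCc3ccccc3)cc2O[C@H](c2ccc(OCc3ccccc3)c(OCc3ccccc3)c2)[C@@H]1OC(C)=O | intermediate
8 | acetoxonium-bridged C4 cation triflate (2-methyl-1,3-dioxolan-2-ylium cis-fused across C3–C4 on the face of the 3-oxygen; formed in the flask) | CC1=[O+][C@@H]2c3c(OCc4ccccc4)cc(OCc4ccccc4)cc3O[C@H](c3ccc(OCc4ccccc4)c(OCc4ccccc4)c3)[C@@H]2O1.[O-]S(=O)(=O)C(F)(F)F | intermediate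
9 | methyl 2-{(2R,3R,4S)-3-acetoxy-5,7-bis(benzyloxy)-2-[3,4-bis(benzyloxy)phenyl]chroman-4-yl}acetate | COC(=O)C[C@H]1c2c(OCc3ccccc3)cc(OCc3ccccc3)cc2O[C@H](c2ccc(OCc3ccccc3)c(OCc3ccccc3)c2)[C@@H]1OC(C)=O | intermediate
10 | C8 dimethyliminium chloride of 9 (formed in the flask) | COC(=O)C[C@H]1c2c(OCc3ccccc3)cc(OCc3ccccc3)c(C=[N+](C)C)c2O[C@H](c2ccc(OCc3ccccc3)c(OCc3ccccc3)c2)[C@@H]1OC(C)=O.[Cl-] | intermediate
11 | methyl 2-{(2R,3R,4S)-3-acetoxy-5,7-bis(benzyloxy)-2-[3,4-bis(benzyloxy)phenyl]-8-formylchroman-4-yl}acetate | COC(=O)C[C@H]1c2c(OCc3ccccc3)cc(OCc3ccccc3)c(C=O)c2O[C@H](c2ccc(OCc3ccccc3)c(OCc3ccccc3)c2)[C@@H]1OC(C)=O | intermediate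
12 | 3,5-bis(benzyloxy)phenol | Oc1cc(OCc2ccccc2)cc(OCc2ccccc2)c1 | starting material
13 | bromomagnesium 3,5-bis(benzyloxy)phenoxide (formed in the flask) | Br[Mg]Oc1cc(OCc2ccccc2)cc(OCc2ccccc2)c1 | intermediate
14 | methyl 2-{(2R,3R,4S)-3-acetoxy-5,7-bis(benzyloxy)-2-[3,4-bis(benzyloxy)phenyl]-8-[(2,4-bis(benzyloxy)-6-hydroxyphenyl)(hydroxy)methyl]chroman-4-yl}acetate, both carbinol epimers | COC(=O)C[C@H]1c2c(OCc3ccccc3)cc(OCc3ccccc3)c(C(O)c3c(O)cc(OCc4ccccc4)cc3OCc4ccccc4)c2O[C@H](c2ccc(OCc3ccccc3)c(OCc3ccccc3)c2)[C@@H]1OC(C)=O | intermediate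
15 | ortho-quinone methide: the 8-{(Z)-[2,4-bis(benzyloxy)-6-oxocyclohexa-2,4-dien-1-ylidene]methyl} derivative of 9, methide aryl syn to the carbonyl (formed in the flask) | COC(=O)C[C@H]1c2c(OCc3ccccc3)cc(OCc3ccccc3)c(/C=C3\C(=O)C=C(OCc4ccccc4)C=C3OCc4ccccc4)c2O[C@H](c2ccc(OCc3ccccc3)c(OCc3ccccc3)c2)[C@@H]1OC(C)=O | intermediate
16 | cycloadduct: methyl ester, lower 3-acetate, octa-O-benzyl epicatechin-(4β→8)-epicatechin-4β-acetic ester with pinacolboryl in place of the upper 3-hydroxyl (upper unit 2S,3R,4R by the CIP rules, 2,3-cis, 3,4-trans; lower unit 2R,3R,4S) | COC(=O)C[C@H]1c2c(OCc3ccccc3)cc(OCc3ccccc3)c([C@H]3c4c(OCc5ccccc5)cc(OCc5ccccc5)cc4O[C@H](c4ccc(OCc5ccccc5)c(OCc5ccccc5)c4)[C@@H]3B6OC(C)(C)C(C)(C)O6)c2O[C@H](c2ccc(OCc3ccccc3)c(OCc3ccccc3)c2)[C@@H]1OC(C)=O | intermediate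
17 | octa-O-benzyl epicatechin-(4β→8)-4β-(carboxymethyl)epicatechin (upper 2R,3R,4R; lower 2R,3R,4S) | O=C(O)C[C@H]1c2c(OCc3ccccc3)cc(OCc3ccccc3)c([C@H]3c4c(OCc5ccccc5)cc(OCc5ccccc5)cc4O[C@H](c4ccc(OCc5ccccc5)c(OCc5ccccc5)c4)[C@@H]3O)c2O[C@H](c2ccc(OCc3ccccc3)c(OCc3ccccc3)c2)[C@@H]1O | intermediate
18 | epicatechin-(4β→8)-4β-(carboxymethyl)epicatechin (upper 2R,3R,4R; lower 2R,3R,4S) | O=C(O)C[C@H]1c2c(O)cc(O)c([C@H]3c4c(O)cc(O)cc4O[C@H](c4ccc(O)c(O)c4)[C@@H]3O)c2O[C@H](c2ccc(O)c(O)c2)[C@@H]1O | target

**Count**
Total steps: 11. Longest linear sequence: 9 steps (4 → 18, steps 3 to 11); steps 1 and 2 form the side branch to 3.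

**Steps most likely to fail**

Step 9 (the proposed new method). The quinone methide may be consumed by Friedel–Crafts attack of the free positions of its own phloroglucinol rings faster than by the hindered alkene. Boron may be lost by alkenyl transfer instead of ring closure. Face or endo/exo selectivity may be poor. The fallback uses known chemistry and makes the interflavan C4–C8 bond instead. It sets out from acetate 7 (the C4 electrophile) and ester 9 (3 equiv, nucleophilic at C8), which are combined with catalytic TMSOTf in CH2Cl2 at −78 °C. The participating 3-acetate of 7 directs attack to the 4β face and should give the diacetylated octa-O-benzyl dimer methyl ester F1. LiOH in THF/MeOH/H2O then cleaves both acetates and the methyl ester, and the route is rejoined at 17.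

Step 8. The magnesium benzhydrolate may ionise and be captured by a second phenoxide (triarylmethane formation), or the hindered, electron-rich aldehyde may fail to react. The fallback is a boron-templated condensation that sets out from 11 and 12: with PhB(OH)2 and catalytic propionic acid in toluene at reflux with removal of water they should give the cyclic phenylboronate of the benzhydrol, the 2-phenyl-4H-1,3,2-benzodioxaborin F2, which can be purified. Transesterification with propane-1,3-diol in THF at rt releases the benzhydrol, and the route is rejoined at 14.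

Step 7. Formylation may occur at C6 in competition with C8, or conversion may stall. The fallback sets out from 9: bromination with NBS in CH2Cl2 at −78 °C → 0 °C, known to be C8-selective for 5,7-di-O-benzylflavans, gives the 8-bromide F3. Reductive carbonylation (Pd(OAc)2 as divalent palladium precatalyst, di(1-adamantyl)-n-butylphosphine, CO/H2, TMEDA, toluene, 100 °C) then gives the aldehyde, and the route is rejoined at 11.

**Further compounds**
F1 | step 9 | methyl ester of octa-O-benzyl 3-O-acetyl-epicatechin-(4β→8)-3-O-acetyl-4β-(carboxymethyl)epicatechin | COC(=O)C[C@H]1c2c(OCc3ccccc3)cc(OCc3ccccc3)c([C@H]3c4c(OCc5ccccc5)cc(OCc5ccccc5)cc4O[C@H](c4ccc(OCc5ccccc5)c(OCc5ccccc5)c4)[C@@H]3OC(C)=O)c2O[C@H](c2ccc(OCc3ccccc3)c(OCc3ccccc3)c2)[C@@H]1OC(C)=O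
F2 | step 8 | 2-phenyl-4H-1,3,2-benzodioxaborin of benzhydrol 14 (5,7-bis(benzyloxy) on the benzo ring, C4 of the boron heterocycle bonded to C8 of the flavan; both C4 epimers) | COC(=O)C[C@H]1c2c(OCc3ccccc3)cc(OCc3ccccc3)c(C3OB(c4ccccc4)Oc4cc(OCc5ccccc5)cc(OCc5ccccc5)c34)c2O[C@H](c2ccc(OCc3ccccc3)c(OCc3ccccc3)c2)[C@@H]1OC(C)=O
F3 | step 7 | methyl 2-{(2R,3R,4S)-3-acetoxy-5,7-bis(benzyloxy)-2-[3,4-bis(benzyloxy)phenyl]-8-bromochroman-4-yl}acetate | COC(=O)C[C@H]1c2c(OCc3ccccc3)cc(OCc3ccccc3)c(Br)c2O[C@H](c2ccc(OCc3ccccc3)c(OCc3ccccc3)c2)[C@@H]1OC(C)=O
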